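**Strategy.** The decalin is numbered as a labdane: ring A is C1–C5 plus C10, ring B is C5–C10, with C10 the methylated quaternary carbon, C8 the methylated and C9 the chain-bearing alkene carbon. Ring B is read as two three-carbon units, C8–C9–C10 (an ethyl ketone, as its silyl enol ether) and C5–C6–C7 (an enal), held together only by the C1–C4 chain. One catalytic, enantioselective operation joins C10 to C5 by Mukaiyama–Michael addition (ring A) and then C8 to C7 by aldol condensation (ring B), converting an open-chain enal into the bicyclic enone with both stereocentres. The C9 oxygen then becomes the enol triflate through which the side chain is attached.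

Key step: step 5

Remark: the enol ethers 6, 8 and 9 are carried as E/Z mixtures at the fully substituted enol ether double bond (left undefined in the SMILES); both isomers should converge on 11.

Step 1
Reactants: 1 methyl 3,3-dimethylpent-4-enoate
Product: 2 3,3-dimethylpent-4-en-1-ol
Conditions: LiAlH4, Et2O, 0 °C to rt
Reagents that add atoms: none
Why: LiAlH4 reduction of the ester to the primary alcohol should be clean because the isolated vinyl group and the quaternary carbon are inert to hydride.

Step 2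
Reactants: 2 3,3-dimethylpent-4-en-1-ol
Product: 3 5-bromo-3,3-dimethylpent-1-ene
Conditions: CBr4, PPh3, CH2Cl2, 0 °C
Reagents that add atoms: carbon tetrabromide, BrC(Br)(Br)Br
Why: The Appel reaction converts the unhindered primary alcohol into the bromide under neutral conditions that leave the alkene untouched.

Step 3
Reactants: 3 5-bromo-3,3-dimethylpent-1-ene; 4 2-methylpent-1-en-3-one
Product: 6 triethyl[(4,8,8-trimethyldeca-3,9-dien-3-yl)oxy]silane (E/Z mixture), via Grignard reagent 5 (not isolated)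
Conditions: Mg, THF, rt; then CuBr·SMe2 (5 mol %), Et3SiCl, HMPA, 4, THF, −78 °C
Reagents that add atoms: chlorotriethylsilane, CC[Si](Cl)(CC)CC
Why: Copper-catalysed conjugate addition of the Grignard reagent to the vinyl ketone with O-silylation in the same flask should fix the enol ether regiospecifically at the methyl-bearing carbon (the future C10), which enolisation of the free ketone could not secure.

Step 4
Reactants: 6 triethyl[(4,8,8-trimethyldeca-3,9-dien-3-yl)oxy]silane; 7 (2E)-but-2-enal
Product: 8 (2E)-4,4,8-trimethyl-9-[(triethylsilyl)oxy]undeca-2,8-dienal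
Conditions: second-generation Hoveyda–Grubbs catalyst RuCl2(H2IMes)(=CH-C6H4-2-OiPr) (5 mol %), CH2Cl2, 40 °C
Reagents that add atoms: none
Why: Olefin cross-metathesis of the terminal vinyl group with crotonaldehyde should give the E-enal with loss of propene, the fully substituted silyl enol ether being too hindered to enter the catalytic cycle.

Step 5
Reactants: 8 (2E)-4,4,8-trimethyl-9-[(triethylsilyl)oxy]undeca-2,8-dienal
Product: 11 (4aS,8aS)-2,5,5,8a-tetramethyl-4a,5,6,7,8,8a-hexahydronaphthalen-1(4H)-one, via iminium ion 9 (not isolated), via keto aldehyde 10 (not isolated)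
Conditions: (2S,5S)-5-benzyl-2-tert-butyl-3-methylimidazolidin-4-one (20 mol %), 2,4-dinitrobenzoic acid (20 mol %), H2O (2 equiv), CH2Cl2/i-PrOH, −30 °C; then TsOH·H2O, toluene, 70 °C, same flask
Reagents that add atoms: none
Why: The amine salt condenses with the enal to the E-iminium ion 9, whose β-carbon C5 is attacked by the fully substituted enol ether carbon C10 in a 6-(enolexo)-exo-trig closure of ring A (intramolecular Mukaiyama–Michael addition), after which water releases triethylsilanol, the catalyst and keto aldehyde 10. Acid then drives a 6-(enolendo)-exo-trig aldol addition of the ketone CH2 (C8) to the aldehyde carbon C7 and dehydration, which closes ring B. The closest known reactions are the iminium-catalysed Mukaiyama–Michael addition of silyl enol ethers to enals and the aldol condensation of 1,5-keto aldehydes. C5 is set by the catalyst, whose benzyl and tert-butyl groups cover one face of the iminium ion so that C10 should add to the open face (5S); C10 is set by a chair transition state in which its methyl group is axial and the bulkier oxygenated carbon equatorial, away from the axial methyl on C4 (10S, trans to H-5). The step needs conjugate instead of carbonyl addition, secured by iminium activation and by the eight-membered ring that carbonyl addition would require, and a single aldol mode, secured because the only other enol would close a four-membered ring; the enal has no γ-hydrogen, so no dienamine can form.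

Step 6
Reactants: 11 (4aS,8aS)-2,5,5,8a-tetramethyl-4a,5,6,7,8,8a-hexahydronaphthalen-1(4H)-one
Product: 13 (4aS,8aS)-2,5,5,8a-tetramethyl-3,4,4a,5,6,7,8,8a-octahydronaphthalen-1-yl trifluoromethanesulfonate, via lithium enolate 12 (not isolated)
Conditions: LiBH(s-Bu)3, THF, −78 °C; then PhNTf2, −78 °C to 0 °C
Reagents that add atoms: N-phenylbis(trifluoromethanesulfonimide), O=S(=O)(N(c1ccccc1)S(=O)(=O)C(F)(F)F)C(F)(F)F
Why: Conjugate reduction by the bulky borohydride (the carbonyl is shielded by quaternary C10) should give the C8=C9 enolate regiospecifically, and its O-triflation (reductive enolate triflation) fixes the tetrasubstituted double bond and leaves C7 as CH2.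

Step 7
Reactants: 13 (4aS,8aS)-2,5,5,8a-tetramethyl-3,4,4a,5,6,7,8,8a-octahydronaphthalen-1-yl trifluoromethanesulfonate; 14 tributyl(ethenyl)stannane
Product: 15 (4aS,8aS)-5-ethenyl-1,1,4a,6-tetramethyl-1,2,3,4,4a,7,8,8a-octahydronaphthalene
Conditions: Pd(PPh3)4 (5 mol %), LiCl, THF, 65 °C
Reagents that add atoms: none
Why: Stille coupling of the hindered enol triflate with the small vinylstannane in the presence of LiCl should install C11 and C12 without moving the ring double bond.

Step 8
Reactants: 16 but-2-yne-1,4-diol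
Product: 17 4-[(tert-butyldimethylsilyl)oxy]but-2-yn-1-ol
Conditions: t-BuMe2SiCl (1 equiv), imidazole, DMF, 0 °C, 16 in excess
Reagents that add atoms: tert-butylchlorodimethylsilane, CC(C)(C)[Si](C)(C)Cl
Why: Silyl ether formation on the symmetrical diol used in excess should give the mono-ether, which differentiates the two future CH2O arms.

Step 9
Reactants: 17 4-[(tert-butyldimethylsilyl)oxy]but-2-yn-1-ol
Product: 19 (2Z)-4-[(tert-butyldimethylsilyl)oxy]-3-iodobut-2-en-1-ol, via cyclic alkenylalanate 18 (not isolated)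
Conditions: NaAlH2(OCH2CH2OMe)2, Et2O, 0 °C; then I2, THF, −78 °C
Reagents that add atoms: iodine, [I][I]
Why: Hydroxyl-directed trans-hydroalumination places aluminium on the distal alkyne carbon within a five-membered alkoxyalanate, and iodinolysis of the C–Al bond with retention should give the Z-iodoalkene in which iodine and the CH2OH arm are cis.

Step 10
Reactants: 15 (4aS,8aS)-5-ethenyl-1,1,4a,6-tetramethyl-1,2,3,4,4a,7,8,8a-octahydronaphthalene; 19 (2Z)-4-[(tert-butyldimethylsilyl)oxy]-3-iodobut-2-en-1-ol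
Product: 21 (2E)-3-{[(tert-butyldimethylsilyl)oxy]methyl}-5-[(4aS,8aS)-2,5,5,8a-tetramethyl-3,4,4a,5,6,7,8,8a-octahydronaphthalen-1-yl]pent-2-en-1-ol, via alkylborane 20 (not isolated)
Conditions: 9-BBN, THF, rt; then 19, PdCl2(dppf) (5 mol %), AsPh3, aq. NaOH, THF/DMF, rt
Reagents that add atoms: none
Why: 9-BBN should hydroborate only the terminal vinyl carbon (anti-Markovnikov, the tetrasubstituted alkene being inert), and B-alkyl Suzuki–Miyaura coupling with the vinyl iodide proceeds with retention, so C12 ends up cis to the CH2OH arm as the E-alkene of the target requires.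

Step 11
Reactants: 21 (2E)-3-{[(tert-butyldimethylsilyl)oxy]methyl}-5-[(4aS,8aS)-2,5,5,8a-tetramethyl-3,4,4a,5,6,7,8,8a-octahydronaphthalen-1-yl]pent-2-en-1-ol
Product: 22 (2E)-3-{[(tert-butyldimethylsilyl)oxy]methyl}-5-[(4aS,8aS)-2,5,5,8a-tetramethyl-3,4,4a,5,6,7,8,8a-octahydronaphthalen-1-yl]pent-2-enal
Conditions: MnO2, CH2Cl2, rt
Reagents that add atoms: none
Why: MnO2 oxidises the only free, allylic hydroxyl group to the enal and should not touch the silyl ether or move the double bonds.

Step 12
Reactants: 22 (2E)-3-{[(tert-butyldimethylsilyl)oxy]methyl}-5-[(4aS,8aS)-2,5,5,8a-tetramethyl-3,4,4a,5,6,7,8,8a-octahydronaphthalen-1-yl]pent-2-enal; 23 2-(dichloromethyl)-4,4,5,5-tetramethyl-1,3,2-dioxaborolane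
Product: 25 tert-butyldimethyl{[(2E,4E)-5-(4,4,5,5-tetramethyl-1,3,2-dioxaborolan-2-yl)-2-{2-[(4aS,8aS)-2,5,5,8a-tetramethyl-3,4,4a,5,6,7,8,8a-octahydronaphthalen-1-yl]ethyl}penta-2,4-dien-1-yl]oxy}silane, via geminal dichromium reagent 24 (not isolated)
Conditions: CrCl2, LiI, THF, rt
Reagents that add atoms: none
Why: Takai–Utimoto olefination with the geminal dichromium reagent formed from the dichloromethylboronate should convert the aldehyde into the alkenylboronate, elimination from the less crowded β-oxido chromium adduct setting the new double bond as E.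

Step 13
Reactants: 25 the (2E,4E)-dienylboronate; 26 4-bromofuran-2(5H)-one
Product: 27 4-[(1E,3E)-4-{[(tert-butyldimethylsilyl)oxy]methyl}-6-[(4aS,8aS)-2,5,5,8a-tetramethyl-3,4,4a,5,6,7,8,8a-octahydronaphthalen-1-yl]hexa-1,3-dien-1-yl]furan-2(5H)-one
Conditions: Pd(PPh3)4 (5 mol %), K3PO4, THF/H2O, 40 °C
Reagents that add atoms: none
Why: Suzuki–Miyaura coupling of the dienylboronate with the β-bromobutenolide, an activated vinylogous acyl bromide, should proceed under mild base with retention of both double-bond geometries.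

Step 14
Reactants: 27 the silyl ether of the target
Product: 28 4-[(1E,3E)-4-(hydroxymethyl)-6-[(4aS,8aS)-2,5,5,8a-tetramethyl-3,4,4a,5,6,7,8,8a-octahydronaphthalen-1-yl]hexa-1,3-dien-1-yl]furan-2(5H)-one
Conditions: HF·pyridine, pyridine, THF, 0 °C
Reagents that add atoms: none
Why: Buffered fluoride-mediated desilylation cleaves the primary silyl ether under conditions that should neither open the butenolide nor isomerise the triene.

**Compound list**

1 | methyl 3,3-dimethylpent-4-enoate | COC(=O)CC(C)(C)C=C | starting material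
2 | 3,3-dimethylpent-4-en-1-ol | OCCC(C)(C)C=C | intermediate
3 | 5-bromo-3,3-dimethylpent-1-ene | BrCCC(C)(C)C=C | intermediate
4 | 2-methylpent-1-en-3-one | C=C(C)C(=O)CC | starting material
5 | (3,3-dimethylpent-4-en-1-yl)magnesium bromide | C=CC(C)(C)CC[Mg]Br | intermediate (not isolated)
6 | triethyl[(4,8,8-trimethyldeca-3,9-dien-3-yl)oxy]silane, E/Z mixture | CCC(O[Si](CC)(CC)CC)=C(C)CCCC(C)(C)C=C | intermediate
7 | (2E)-but-2-enal | C/C=C/C=O | starting material
8 | (2E)-4,4,8-trimethyl-9-[(triethylsilyl)oxy]undeca-2,8-dienal | CCC(O[Si](CC)(CC)CC)=C(C)CCCC(C)(C)/C=C/C=O | intermediate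
9 | iminium ion of 8 with (2S,5S)-5-benzyl-2-tert-butyl-3-methylimidazolidin-4-one, 2,4-dinitrobenzoate salt | CCC(O[Si](CC)(CC)CC)=C(C)CCCC(C)(C)/C=C/C=[N+]1[C@@H](Cc2ccccc2)C(=O)N(C)[C@H]1C(C)(C)C.[O-]C(=O)c1ccc(cc1[N+](=O)[O-])[N+](=O)[O-] | intermediate (not isolated)
10 | 2-[(1S,2S)-2,6,6-trimethyl-2-propanoylcyclohexyl]acetaldehyde | CCC(=O)[C@@]1(C)CCCC(C)(C)[C@@H]1CC=O | intermediate (not isolated)
11 | (4aS,8aS)-2,5,5,8a-tetramethyl-4a,5,6,7,8,8a-hexahydronaphthalen-1(4H)-one | CC1=CC[C@H]2C(C)(C)CCC[C@]2(C)C1=O | intermediate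
12 | lithium (4aS,8aS)-2,5,5,8a-tetramethyl-3,4,4a,5,6,7,8,8a-octahydronaphthalen-1-olate | CC1=C(O[Li])[C@@]2(C)CCCC(C)(C)[C@@H]2CC1 | intermediate (not isolated)
13 | (4aS,8aS)-2,5,5,8a-tetramethyl-3,4,4a,5,6,7,8,8a-octahydronaphthalen-1-yl trifluoromethanesulfonate | CC1=C(OS(=O)(=O)C(F)(F)F)[C@@]2(C)CCCC(C)(C)[C@@H]2CC1 | intermediate
14 | tributyl(ethenyl)stannane | C=C[Sn](CCCC)(CCCC)CCCC | starting material
15 | (4aS,8aS)-5-ethenyl-1,1,4a,6-tetramethyl-1,2,3,4,4a,7,8,8a-octahydronaphthalene | CC1=C(C=C)[C@@]2(C)CCCC(C)(C)[C@@H]2CC1 | intermediate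
16 | but-2-yne-1,4-diol | OCC#CCO | starting material
17 | 4-[(tert-butyldimethylsilyl)oxy]but-2-yn-1-ol | OCC#CCO[Si](C)(C)C(C)(C)C | intermediate
18 | cyclic sodium alkenylalanate (five-membered 1,2-oxaaluminole, Al on the carbon bearing CH2OSi, two 2-methoxyethoxy groups on Al) | [Na+].COCCO[Al-]1(OCCOC)OCC=C1CO[Si](C)(C)C(C)(C)C | intermediate (not isolated)
19 | (2Z)-4-[(tert-butyldimethylsilyl)oxy]-3-iodobut-2-en-1-ol | OC/C=C(I)/CO[Si](C)(C)C(C)(C)C | intermediate
20 | 9-{2-[(4aS,8aS)-2,5,5,8a-tetramethyl-3,4,4a,5,6,7,8,8a-octahydronaphthalen-1-yl]ethyl}-9-borabicyclo[3.3.1]nonane | CC1=C(CCB3C4CCCC3CCC4)[C@@]2(C)CCCC(C)(C)[C@@H]2CC1 | intermediate (not isolated)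
21 | (2E)-3-{[(tert-butyldimethylsilyl)oxy]methyl}-5-[(4aS,8aS)-2,5,5,8a-tetramethyl-3,4,4a,5,6,7,8,8a-octahydronaphthalen-1-yl]pent-2-en-1-ol | CC1=C(CC/C(=C\CO)CO[Si](C)(C)C(C)(C)C)[C@@]2(C)CCCC(C)(C)[C@@H]2CC1 | intermediate
22 | (2E)-3-{[(tert-butyldimethylsilyl)oxy]methyl}-5-[(4aS,8aS)-2,5,5,8a-tetramethyl-3,4,4a,5,6,7,8,8a-octahydronaphthalen-1-yl]pent-2-enal | CC1=C(CC/C(=C\C=O)CO[Si](C)(C)C(C)(C)C)[C@@]2(C)CCCC(C)(C)[C@@H]2CC1 | intermediate
23 | 2-(dichloromethyl)-4,4,5,5-tetramethyl-1,3,2-dioxaborolane | ClC(Cl)B1OC(C)(C)C(C)(C)O1 | starting material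
24 | geminal bis(dichlorochromium) reagent, 2-[bis(dichlorochromio)methyl]-4,4,5,5-tetramethyl-1,3,2-dioxaborolane | Cl[Cr](Cl)C([Cr](Cl)Cl)B1OC(C)(C)C(C)(C)O1 | intermediate (not isolated)
25 | tert-butyldimethyl{[(2E,4E)-5-(4,4,5,5-tetramethyl-1,3,2-dioxaborolan-2-yl)-2-{2-[(4aS,8aS)-2,5,5,8a-tetramethyl-3,4,4a,5,6,7,8,8a-octahydronaphthalen-1-yl]ethyl}penta-2,4-dien-1-yl]oxy}silane | CC1=C(CC/C(=C\C=C\B3OC(C)(C)C(C)(C)O3)CO[Si](C)(C)C(C)(C)C)[C@@]2(C)CCCC(C)(C)[C@@H]2CC1 | intermediate
26 | 4-bromofuran-2(5H)-one | BrC1=CC(=O)OC1 | starting material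
27 | 4-[(1E,3E)-4-{[(tert-butyldimethylsilyl)oxy]methyl}-6-[(4aS,8aS)-2,5,5,8a-tetramethyl-3,4,4a,5,6,7,8,8a-octahydronaphthalen-1-yl]hexa-1,3-dien-1-yl]furan-2(5H)-one | CC1=C(CC/C(=C\C=C\C3=CC(=O)OC3)CO[Si](C)(C)C(C)(C)C)[C@@]2(C)CCCC(C)(C)[C@@H]2CC1 | intermediate
28 | 4-[(1E,3E)-4-(hydroxymethyl)-6-[(4aS,8aS)-2,5,5,8a-tetramethyl-3,4,4a,5,6,7,8,8a-octahydronaphthalen-1-yl]hexa-1,3-dien-1-yl]furan-2(5H)-one | CC1=C(CC/C(=C\C=C\C2=CC(=O)OC2)CO)[C@@]2(C)CCCC(C)(C)[C@@H]2CC1 | target

**Total step count:** 14.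
**Longest linear sequence:** 12 steps (steps 1–7 and 10–14; steps 8 and 9 make the iodide 19).

**Steps most likely to fail**

Step 5. The acid co-catalyst may protodesilylate the enol ether before ring A closes, or facial and chair control may be weak in a conjugate addition that joins a quaternary carbon to a carbon next to another quaternary carbon. The fallback replaces catalyst control by an auxiliary and the aldol closure by a Claisen closure; it sets out from 6 and comes back at 11. Cross-metathesis of 6 with (4S)-3-acryloyl-4-benzyl-1,3-oxazolidin-2-one (same ruthenium catalyst) should give the enoyl oxazolidinone F1. TiCl4 in CH2Cl2 at −78 °C chelates the imide in its s-cis form, so that the benzyl group covers the same face of C5 as the organocatalyst does, and the intramolecular Mukaiyama–Michael addition should give the keto imide F2. NaN(SiMe3)2 in THF then closes ring B by Claisen condensation of the ketone CH2 onto the imide carbonyl with loss of the auxiliary, giving the dione F3. Tf2O and Et3N should triflate the less hindered C7 oxygen to the enol triflate F4, and Pd(OAc)2, PPh3, HCO2H and Et3N reduce the C–OTf bond to give 11.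

Step 4. Metathesis at a vinyl group attached to a quaternary carbon may be slow enough for the catalyst to decay, and the enol ether may hydrolyse during the long reaction. The fallback avoids metathesis; it sets out from 3 and comes back at iminium ion 9 in the flask of step 5. Ozonolysis of 3 (O3, CH2Cl2, −78 °C, then PPh3) gives 4-bromo-2,2-dimethylbutanal F5. Wittig reaction with (triphenylphosphoranylidene)acetaldehyde in hot toluene gives the bromo enal F6, and HC(OMe)3 with pyridinium tosylate in MeOH gives the dimethyl acetal F7. Magnesium converts F7 into the Grignard reagent F8, which is added to 4 under the conditions of step 3 to give the silyl enol ether acetal F9. Under the conditions of step 5 the acid and water open the acetal of F9 and the amine captures the enal as 9, from which the route continues.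

Step 13. Aqueous base may open or isomerise the butenolide, and the dienylboronate may protodeboronate before transmetalation. The fallback reverses the polarity and uses a base-free coupling; it sets out from 22 and 26 and comes back at 27. Takai iodo-olefination of 22 (CHI3, CrCl2, THF) gives the (E,E)-dienyl iodide F10. Stannylation of 26 with hexabutylditin and Pd(PPh3)4 gives 4-(tributylstannyl)furan-2(5H)-one F11. Stille coupling of F10 with F11 (Pd2(dba)3, AsPh3, CuI, NMP, rt) gives 27.

**Further compounds**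

F1 | step 5 | (4S)-4-benzyl-3-[(2E)-4,4,8-trimethyl-9-[(triethylsilyl)oxy]undeca-2,8-dienoyl]-1,3-oxazolidin-2-one | CCC(O[Si](CC)(CC)CC)=C(C)CCCC(C)(C)/C=C/C(=O)N1[C@@H](Cc2ccccc2)COC1=O
F2 | step 5 | (4S)-4-benzyl-3-{[(1S,2S)-2,6,6-trimethyl-2-propanoylcyclohexyl]acetyl}-1,3-oxazolidin-2-one | CCC(=O)[C@@]1(C)CCCC(C)(C)[C@@H]1CC(=O)N1[C@@H](Cc2ccccc2)COC1=O
F3 | step 5 | (4aS,8aS)-2,5,5,8a-tetramethyl-4a,5,6,7,8,8a-hexahydronaphthalene-1,3(2H,4H)-dione | CC1C(=O)C[C@H]2C(C)(C)CCC[C@]2(C)C1=O
F4 | step 5 | (4aS,8aS)-3,4a,8,8-tetramethyl-4-oxo-1,4,4a,5,6,7,8,8a-octahydronaphthalen-2-yl trifluoromethanesulfonate | CC1=C(OS(=O)(=O)C(F)(F)F)C[C@H]2C(C)(C)CCC[C@]2(C)C1=O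
F5 | step 4 | 4-bromo-2,2-dimethylbutanal | O=CC(C)(C)CCBr
F6 | step 4 | (2E)-6-bromo-4,4-dimethylhex-2-enal | O=C/C=C/C(C)(C)CCBr
F7 | step 4 | (2E)-6-bromo-1,1-dimethoxy-4,4-dimethylhex-2-ene | COC(OC)/C=C/C(C)(C)CCBr
F8 | step 4 | [(4E)-6,6-dimethoxy-3,3-dimethylhex-4-en-1-yl]magnesium bromide | COC(OC)/C=C/C(C)(C)CC[Mg]Br
F9 | step 4 | triethyl{[(9E)-11,11-dimethoxy-4,8,8-trimethylundeca-3,9-dien-3-yl]oxy}silane | CCC(O[Si](CC)(CC)CC)=C(C)CCCC(C)(C)/C=C/C(OC)OC
F10 | step 13 | tert-butyl{[(2E,4E)-5-iodo-2-{2-[(4aS,8aS)-2,5,5,8a-tetramethyl-3,4,4a,5,6,7,8,8a-octahydronaphthalen-1-yl]ethyl}penta-2,4-dien-1-yl]oxy}dimethylsilane | CC1=C(CC/C(=C\C=C\I)CO[Si](C)(C)C(C)(C)C)[C@@]2(C)CCCC(C)(C)[C@@H]2CC1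
F11 | step 13 | 4-(tributylstannyl)furan-2(5H)-one | CCCC[Sn](CCCC)(CCCC)C1=CC(=O)OC1
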